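**Retrosynthetic overview**
- Target ⇐ double O-methylation and ester hydrolysis of a 5-hydroxy-4-pyridone-2-carboxylic acid, itself made from the matching 3-hydroxy-4-pyranone by oxygen-to-nitrogen exchange with ammonia.
- The 3-hydroxy-4-pyranone ⇐ oxidative ring expansion (Achmatowicz type, continued to the γ-pyrone) of a furan: furan C2–C5 plus the carbinol carbon become the five ring carbons of the pyridine.
- The furyl thiazolyl carbinol ⇐ a 4-lithiothiazole plus methyl 5-formylfuran-2-carboxylate, made by formylation of methyl furan-2-carboxylate.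
- The thiazole fragment ⇐ C2-selective B-alkyl Suzuki coupling of 2,4-dibromothiazole with (S)-hept-6-en-2-ol, from (S)-propylene oxide and a butenyl Grignard reagent; this supplies the only stereocenter.
- Ring order: thiazole and furan are bought intact; the pyranone ring is formed from the furan in step 5 and the pyridine ring from the pyranone in step 6.

Assumption: the stereocenter in the SMILES is read as (S) (a (6S)-6-hydroxyheptyl chain); but-3-en-1-ylmagnesium bromide and 9-BBN are used as purchased THF solutions.

**Step 1**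
Reactants: 1 (2S)-2-methyloxirane; 2 but-3-en-1-ylmagnesium bromide
Product: 3 (2S)-hept-6-en-2-ol
Conditions: CuBr·SMe2 (5 mol%), THF, −30 → 0 °C; then 1 M HCl
Reagents that add atoms: none
Why: Copper-catalysed SN2 ring opening of the epoxide by the Grignard reagent occurs at the unsubstituted CH2 carbon, so the (S) center bought with 1 is carried unchanged into the carbinol of 3, the only stereocenter of the target.

**Step 2**
Reactants: 3 (2S)-hept-6-en-2-ol; 4 2,4-dibromo-1,3-thiazole
Product: 6 (2S)-7-(4-bromo-1,3-thiazol-2-yl)heptan-2-ol, via bis-boryl adduct 5 (not isolated)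
Conditions: 9-BBN (2.2 equiv), THF, 0 °C → rt; then 4, PdCl2(dppf) (5 mol%), K3PO4 (3 equiv, aq.), DMF, 55 °C
Reagents that add atoms: none
Why: Anti-Markovnikov hydroboration puts boron on the terminal carbon (the second equivalent of 9-BBN is taken up by the hydroxyl as a borinate that hydrolyses on work-up), and the B-alkyl Suzuki–Miyaura coupling is selective for C2–Br of 4 because zerovalent palladium inserts first into the carbon–bromine bond flanked by sulfur and nitrogen; the carbinol center is not touched.

**Step 3**
Reactants: 7 methyl furan-2-carboxylate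
Product: 8 methyl 5-formylfuran-2-carboxylate
Conditions: POCl3 (1.5 equiv), DMF, 0 → 95 °C; then ice-water
Reagents that add atoms: N,N-dimethylformamide CN(C)C=O; water O
Why: Vilsmeier–Haack formylation takes place at C5, the only free alpha position of the furan and the one least deactivated by the ester.

**Step 4**
Reactants: 6 (2S)-7-(4-bromo-1,3-thiazol-2-yl)heptan-2-ol; 8 methyl 5-formylfuran-2-carboxylate
Product: 10 methyl 5-(hydroxy{2-[(6S)-6-hydroxyheptyl]-1,3-thiazol-4-yl}methyl)furan-2-carboxylate, via dilithio species 9 (not isolated)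
Conditions: n-BuLi (2.1 equiv), THF, −78 °C; then 8 (1.1 equiv), −78 °C; then AcOH
Reagents that add atoms: none
Why: The first equivalent of n-BuLi deprotonates the hydroxyl and the second effects bromine–lithium exchange at C4, and the 4-lithiothiazole adds to the aldehyde far faster than to the ester at −78 °C (1,2-addition of an organolithium); the new carbinol center forms as an epimer mixture and is destroyed in step 5.

**Step 5**
Reactants: 10 methyl 5-(hydroxy{2-[(6S)-6-hydroxyheptyl]-1,3-thiazol-4-yl}methyl)furan-2-carboxylate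
Product: 13 methyl 5-hydroxy-6-{2-[(6S)-6-hydroxyheptyl]-1,3-thiazol-4-yl}-4-oxo-4H-pyran-2-carboxylate, via hemiketal pyranone 11 (not isolated), via bromo enone 12 (not isolated)
Conditions: 48% aq. HBr (1.1 equiv), Br2 (2.05 equiv), MeCN–H2O 1:1, −10 → 0 °C; then 70 °C, 2 h
Reagents that add atoms: water O
Why: Proposed new method: a one-flask Achmatowicz oxidative ring expansion continued to the γ-pyrone (the reaction type by which 2-furylcarbinols are converted into maltol-type 3-hydroxy-4-pyranones with two equivalents of halogen in water) is applied to a furan carrying an ester and a thiazolyl carbinol; the first Br2 adds across the furan 2,5-positions, water gives the cis-ene-dione and the carbinol oxygen closes it to hemiketal 11, the second Br2 adds to the enone and loses HBr to give 12, and on warming enolisation, allylic transposition of water from C6 to C4 and loss of HBr give pyrone 13 with the oxygen pattern of the target; prior protonation of the thiazole by HBr shields it from bromination and the ester prevents bromodecarboxylation.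

**Step 6**
Reactants: 13 methyl 5-hydroxy-6-{2-[(6S)-6-hydroxyheptyl]-1,3-thiazol-4-yl}-4-oxo-4H-pyran-2-carboxylate
Product: 15 5-hydroxy-6-{2-[(6S)-6-hydroxyheptyl]-1,3-thiazol-4-yl}-4-oxo-1,4-dihydropyridine-2-carboxylic acid, via pyranone acid 14 (not isolated)
Conditions: LiOH (2.1 equiv), MeOH–H2O, 0 °C → rt; then 28% aq. NH3, sealed tube, 90 °C; AcOH to pH 3
Reagents that add atoms: lithium hydroxide [Li+].[OH-]; ammonia N
Why: Saponification first frees the carboxylate so that ammonia cannot form the amide, and ammonia then adds to the γ-pyrone, opens the ring and recloses through nitrogen (ANRORC-type oxygen-to-nitrogen exchange, the reaction type that turns comenic acid into comenamic acid), which creates the pyridine ring. Any ester already hydrolysed in step 5 converges here.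

**Step 7**
Reactants: 15 5-hydroxy-6-{2-[(6S)-6-hydroxyheptyl]-1,3-thiazol-4-yl}-4-oxo-1,4-dihydropyridine-2-carboxylic acid
Product: 17 6-{2-[(6S)-6-hydroxyheptyl]-1,3-thiazol-4-yl}-4,5-dimethoxypyridine-2-carboxylic acid, via methyl ester 16 (not isolated)
Conditions: MeI (3.5 equiv), K2CO3 (4 equiv), DMF, 40 °C; remove excess MeI; then LiOH, THF–H2O, rt; 1 M HCl to pH 3
Reagents that add atoms: iodomethane CI; lithium hydroxide [Li+].[OH-]
Why: The carboxylate and the phenolic hydroxyl are O-methylated and the ambident 4-pyridone is alkylated on oxygen because its nitrogen is flanked by the thiazolyl and ester groups (as with chelidamic esters), after which mild saponification of the methyl ester releases the acid; the unactivated secondary alcohol is not alkylated by K2CO3/MeI (Williamson-type O-alkylation, then ester hydrolysis).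

**Compound list**
1 | (2S)-2-methyloxirane | C[C@H]1CO1 | starting material
2 | but-3-en-1-ylmagnesium bromide | C=CCC[Mg]Br | starting material
3 | (2S)-hept-6-en-2-ol | C=CCCC[C@H](C)O | intermediate
4 | 2,4-dibromo-1,3-thiazole | Brc1csc(Br)n1 | starting material
5 | 9-[(6S)-6-(9-borabicyclo[3.3.1]nonan-9-yloxy)heptyl]-9-borabicyclo[3.3.1]nonane | C[C@H](OB1C2CCCC1CCC2)CCCCCB1C2CCCC1CCC2 | intermediate (not isolated)
6 | (2S)-7-(4-bromo-1,3-thiazol-2-yl)heptan-2-ol | C[C@H](O)CCCCCc1nc(Br)cs1 | intermediate
7 | methyl furan-2-carboxylate | COC(=O)c1ccco1 | starting material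
8 | methyl 5-formylfuran-2-carboxylate | COC(=O)c1ccc(C=O)o1 | intermediate
9 | lithium (2S)-7-(4-lithio-1,3-thiazol-2-yl)heptan-2-olate | C[C@H](O[Li])CCCCCc1nc([Li])cs1 | intermediate (not isolated)
10 | methyl 5-(hydroxy{2-[(6S)-6-hydroxyheptyl]-1,3-thiazol-4-yl}methyl)furan-2-carboxylate (both carbinol epimers) | COC(=O)c1ccc(o1)C(O)c1csc(CCCCC[C@H](C)O)n1 | intermediate
11 | methyl 2-hydroxy-6-{2-[(6S)-6-hydroxyheptyl]-1,3-thiazol-4-yl}-5-oxo-5,6-dihydro-2H-pyran-2-carboxylate (ring centers as a mixture) | COC(=O)C1(O)C=CC(=O)C(O1)c1csc(CCCCC[C@H](C)O)n1 | intermediate (not isolated)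
12 | methyl 4-bromo-2-hydroxy-6-{2-[(6S)-6-hydroxyheptyl]-1,3-thiazol-4-yl}-5-oxo-5,6-dihydro-2H-pyran-2-carboxylate (ring centers as a mixture) | COC(=O)C1(O)C=C(Br)C(=O)C(O1)c1csc(CCCCC[C@H](C)O)n1 | intermediate (not isolated)
13 | methyl 5-hydroxy-6-{2-[(6S)-6-hydroxyheptyl]-1,3-thiazol-4-yl}-4-oxo-4H-pyran-2-carboxylate | COC(=O)c1cc(=O)c(O)c(o1)-c1csc(CCCCC[C@H](C)O)n1 | intermediate
14 | 5-hydroxy-6-{2-[(6S)-6-hydroxyheptyl]-1,3-thiazol-4-yl}-4-oxo-4H-pyran-2-carboxylic acid (present as its lithium salt) | OC(=O)c1cc(=O)c(O)c(o1)-c1csc(CCCCC[C@H](C)O)n1 | intermediate (not isolated)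
15 | 5-hydroxy-6-{2-[(6S)-6-hydroxyheptyl]-1,3-thiazol-4-yl}-4-oxo-1,4-dihydropyridine-2-carboxylic acid | OC(=O)c1cc(=O)c(O)c([nH]1)-c1csc(CCCCC[C@H](C)O)n1 | intermediate
16 | methyl 6-{2-[(6S)-6-hydroxyheptyl]-1,3-thiazol-4-yl}-4,5-dimethoxypyridine-2-carboxylate | COC(=O)c1cc(OC)c(OC)c(n1)-c1csc(CCCCC[C@H](C)O)n1 | intermediate (not isolated)
17 | 6-{2-[(6S)-6-hydroxyheptyl]-1,3-thiazol-4-yl}-4,5-dimethoxypyridine-2-carboxylic acid | COc1cc(C(=O)O)nc(-c2csc(CCCCC[C@H](C)O)n2)c1OC | target

**Step count**
Total steps: 7. Longest linear sequence: 6 (steps 1, 2, 4, 5, 6, 7); step 3 is a one-step side branch.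

**Steps most likely to fail, with fallbacks**

Step 5 is the riskiest. The ester slows the furan oxidation, so bromination at thiazole C5 or oxidation of the side-chain alcohol may compete, and the α-keto-ester hemiketal may fragment on heating. The fallback sets out from 10 and separates the two oxidations. Anodic methoxylation (graphite anode, Et4NOTs, MeOH, 0 °C) gives the 2,5-dimethoxy-2,5-dihydrofuran F1. Formic acid in MeOH closes it to the 6-methoxy pyranone F2. Nucleophilic epoxidation of the enone (t-BuOOH, DBU, CH2Cl2, 0 °C) gives the epoxy ketone F3. Warm 0.5 M H2SO4 in dioxane–H2O (80 °C) then opens the epoxide, eliminates methanol and enolises, and the route is rejoined at 13.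

Step 4 may suffer from proton transfer between the 4-lithiothiazole and the acidic thiazole C5–H or the CH2 next to C2, or from incomplete exchange in the presence of the alkoxide. The fallback sets out from 6 and avoids strong base. Miyaura borylation (B2pin2, PdCl2(dppf), KOAc, dioxane, 90 °C) gives the pinacol boronate F4. A rhodium-catalysed 1,2-addition of F4 to aldehyde 8 ([RhCl(cod)]2, K3PO4, dioxane–H2O, 60 °C) tolerates the free hydroxyl and the ester, and the route is rejoined at 10.

Step 6 may be slow or degradative because the pyranone is present as an enolate dianion and carries a bulky 6-substituent. The fallback sets out from 13 and changes the order of methylation and amination. MeI (1.1 equiv) and K2CO3 in acetone methylate only the acidic enol to give the 5-methoxy pyranone ester F5. Saponification (LiOH) and ammonia exchange on this neutral, more electrophilic pyranone (aq. NH3, 80 °C) give the 5-methoxy pyridone acid F6. MeI and K2CO3 in DMF then give methyl ester 16, where the route is rejoined before the final saponification to 17.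

**Further compounds**
F1 | step 5 | methyl 5-(hydroxy{2-[(6S)-6-hydroxyheptyl]-1,3-thiazol-4-yl}methyl)-2,5-dimethoxy-2,5-dihydrofuran-2-carboxylate | COC(=O)C1(OC)C=CC(OC)(O1)C(O)c1csc(CCCCC[C@H](C)O)n1
F2 | step 5 | methyl 6-{2-[(6S)-6-hydroxyheptyl]-1,3-thiazol-4-yl}-2-methoxy-5-oxo-5,6-dihydro-2H-pyran-2-carboxylate | COC(=O)C1(OC)C=CC(=O)C(O1)c1csc(CCCCC[C@H](C)O)n1
F3 | step 5 | methyl 4-{2-[(6S)-6-hydroxyheptyl]-1,3-thiazol-4-yl}-2-methoxy-5-oxo-3,7-dioxabicyclo[4.1.0]heptane-2-carboxylate | COC(=O)C1(OC)C2OC2C(=O)C(O1)c1csc(CCCCC[C@H](C)O)n1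
F4 | step 4 | (2S)-7-[4-(4,4,5,5-tetramethyl-1,3,2-dioxaborolan-2-yl)-1,3-thiazol-2-yl]heptan-2-ol | C[C@H](O)CCCCCc1nc(cs1)B1OC(C)(C)C(C)(C)O1
F5 | step 6 | methyl 6-{2-[(6S)-6-hydroxyheptyl]-1,3-thiazol-4-yl}-5-methoxy-4-oxo-4H-pyran-2-carboxylate | COC(=O)c1cc(=O)c(OC)c(o1)-c1csc(CCCCC[C@H](C)O)n1
F6 | step 6 | 6-{2-[(6S)-6-hydroxyheptyl]-1,3-thiazol-4-yl}-5-methoxy-4-oxo-1,4-dihydropyridine-2-carboxylic acid | OC(=O)c1cc(=O)c(OC)c([nH]1)-c1csc(CCCCC[C@H](C)O)n1
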